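Everything rests on building ring A instead of buying it: the four contiguous substituted carbons C8a(O), C4a, C5(OMe) and C6(OMe) are the four ring carbons of a squarate-derived cyclobutenone, and the unsubstituted C7H–C8H pair is a vinyl group. Heating the 4-methoxy-4-vinylcyclobutenone that carries a 1-ethoxyvinyl group (masked acetyl) at C2 opens the four-membered ring to a dienylketene, which closes the C8–C8a bond and aromatises, giving in one operation the A-ring phenol with the 5,6-dimethoxy pattern and the acetyl equivalent in place. Enol ether hydrolysis, aroylation with the ring B acid chloride and acid cyclodehydration then form ring C.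

Key step: step 4

Remark on stereochemistry: the target has no stereocentre, so no enantiocontrol is required. The only stereocentre on the route (C4 of cyclobutenones 4, 5, 8 and 9) is racemic and is destroyed in step 4.

Remark on design: the squarate adduct is acylated as its lithium alkoxide, so the enol ether never meets free protic acid. The C4 oxygen is methylated before ring expansion, so the only phenol formed is the one that becomes O1. Flavone numbering is used for ring A atoms and cyclobutenone numbering for the four-membered intermediates.

Step 1
Reactants: 1 ethyl vinyl ether; 2 dimethyl squarate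
Product: 6 3-(1-ethoxyvinyl)-4-methoxycyclobut-3-ene-1,2-dione, via 1-ethoxyvinyllithium 3 (not isolated), via lithium alkoxide adduct 4 (not isolated), via trifluoroacetate ester 5 (not isolated)
Conditions: t-BuLi, THF, −78 → 0 °C; added to 2, THF, −78 °C; TFAA, −78 °C; aq. NaHCO3, 0 °C
Reagents that add atoms: water, O
Why: Deprotonation of the vinyl ether at its α-carbon gives an acetyl-anion equivalent that adds 1,2 to a squarate carbonyl, and trifluoroacetylation of the lithium alkoxide sets off the known acylative rearrangement of squarate adducts (ionisation to a methoxy-stabilised cyclobutenyl cation, hydration at the former C–OMe carbon on bicarbonate work-up, loss of methanol) without free protic acid ever meeting the enol ether.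

Step 2
Reactants: 6 3-(1-ethoxyvinyl)-4-methoxycyclobut-3-ene-1,2-dione; 7 vinylmagnesium bromide
Product: 8 2-(1-ethoxyvinyl)-4-hydroxy-3-methoxy-4-vinylcyclobut-2-en-1-one (racemic)
Conditions: THF, −78 °C; sat. aq. NH4Cl, −78 → 0 °C; crude product kept cold and used directly
Reagents that add atoms: none
Why: Chemoselective 1,2-Grignard addition, in which the carbonyl next to C–OMe is a plain enone carbonyl whereas the other is deactivated as a vinylogous ester, so the vinyl group should enter at the former at −78 °C and create the racemic, later destroyed, quaternary carbinol with the substituent order needed for ring A.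

Step 3
Reactants: 8 2-(1-ethoxyvinyl)-4-hydroxy-3-methoxy-4-vinylcyclobut-2-en-1-one
Product: 9 2-(1-ethoxyvinyl)-3,4-dimethoxy-4-vinylcyclobut-2-en-1-one (racemic)
Conditions: MeI (excess), Ag2O, 4 Å MS, MeCN, rt, dark
Reagents that add atoms: iodomethane, CI
Why: Silver(I) oxide-mediated O-methylation (Purdie-type Williamson etherification) alkylates the tertiary allylic alcohol under near-neutral conditions at room temperature, which should avoid both ring opening of a free alkoxide and premature thermal ring expansion while leaving the enol ether untouched.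

Step 4
Reactants: 9 2-(1-ethoxyvinyl)-3,4-dimethoxy-4-vinylcyclobut-2-en-1-one
Product: 12 2-(1-ethoxyvinyl)-3,4-dimethoxyphenol, via dienylketene 10 (not isolated), via cyclohexadienone 11 (not isolated)
Conditions: PhMe (degassed, 0.01 M), 110 °C, Ar
Reagents that add atoms: none
Why: Heating induces conrotatory 4π electrocyclic opening of the C1–C4 bond of 9 to dienylketene 10, whose ketene C=C, C3=C4 alkene and vinyl group then undergo 6π electrocyclisation joining the ketene carbon (future C8a) to the vinyl CH2 (future C8), and tautomerisation of dienone 11 gives the phenol. The closest known reaction type is the thermal Moore rearrangement of 4-alkenyl-4-alkoxycyclobutenones to phenols. Ring A, the only ring formed, is closed by a thermally allowed disrotatory 6π electrocyclisation that makes the single new skeletal bond C8–C8a. No stereocentre is created, and the racemic C4 centre of 9 becomes the sp2 carbon C6. The selectivity needed is torquoselectivity in the ring opening, the vinyl group having to rotate inward so that it lies cis to the ketene: the C4 methoxy donor prefers outward rotation and so enforces this, and a ketene with the vinyl group outward could only revert to 9. The substituent order is already locked by the regioselective addition of step 2, and high dilution should keep the ketene from being intercepted intermolecularly by enol ether or phenol.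

Step 5
Reactants: 12 2-(1-ethoxyvinyl)-3,4-dimethoxyphenol
Product: 13 1-(6-hydroxy-2,3-dimethoxyphenyl)ethan-1-one
Conditions: 1 M aq. HCl, THF, rt
Reagents that add atoms: water, O
Why: Acid-catalysed enol ether hydrolysis (protonation at the CH2 terminus, hemiketal formation, loss of ethanol) unmasks the methyl ketone, and dilute acid at room temperature should not touch the aryl methyl ethers; ketal-type adducts of the enol ether formed during step 4 converge on the same ketone.

Step 6
Reactants: 14 1,2,4,5-tetramethoxybenzene
Product: 16 2,3,5,6-tetramethoxybenzoic acid, via 2,3,5,6-tetramethoxyphenyllithium 15 (not isolated)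
Conditions: n-BuLi (1.05 equiv), THF, 0 °C → rt; CO2, −78 °C → rt; 1 M aq. HCl
Reagents that add atoms: carbon dioxide, O=C=O
Why: Directed ortho-metalation followed by carboxylation, in which each ring hydrogen of 14 lies between two methoxy groups, so one equivalent of n-BuLi should remove one of them cleanly and carbon dioxide traps the aryllithium as the acid with the ring B substitution pattern.

Step 7
Reactants: 16 2,3,5,6-tetramethoxybenzoic acid
Product: 17 2,3,5,6-tetramethoxybenzoyl chloride
Conditions: (COCl)2, DMF (cat.), CH2Cl2, 0 °C → rt; evaporated and used crude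
Reagents that add atoms: oxalyl chloride, O=C(Cl)C(Cl)=O
Why: Acid chloride formation through the Vilsmeier-type chloroiminium species from oxalyl chloride and catalytic DMF should proceed at or below room temperature despite the two ortho methoxy groups and gives only volatile by-products.

Step 8
Reactants: 13 1-(6-hydroxy-2,3-dimethoxyphenyl)ethan-1-one; 17 2,3,5,6-tetramethoxybenzoyl chloride
Product: 19 1-(6-hydroxy-2,3-dimethoxyphenyl)-3-(2,3,5,6-tetramethoxyphenyl)propane-1,3-dione, via dilithium dianion 18 (not isolated)
Conditions: LiHMDS (3.5 equiv), THF, −78 → −10 °C; 17 in THF, −78 °C → rt; 1 M aq. HCl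
Reagents that add atoms: none
Why: Crossed Claisen-type C-acylation of the ketone enolate within the phenoxide–enolate dianion should give the β-diketone directly, and any O-aroylated material is funnelled to the same product by Baker–Venkataraman acyl migration under the excess amide base.

Step 9
Reactants: 19 1-(6-hydroxy-2,3-dimethoxyphenyl)-3-(2,3,5,6-tetramethoxyphenyl)propane-1,3-dione
Product: 20 5,6,2',3',5',6'-hexamethoxyflavone
Conditions: H2SO4 (cat.), AcOH, 95 °C
Reagents that add atoms: none
Why: Acid-catalysed cyclodehydration (closing stage of the Baker–Venkataraman flavone synthesis), in which 6-exo-trig addition of the phenol to the ring B ketone carbonyl and loss of water give the aromatic 4-pyranone ring C under conditions short and mild enough to spare the six methyl ethers.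

Compound list
1 | ethyl vinyl ether | C=COCC | starting material
2 | dimethyl squarate (3,4-dimethoxycyclobut-3-ene-1,2-dione) | COC1=C(OC)C(=O)C1=O | starting material
3 | 1-ethoxyvinyllithium | [Li]C(=C)OCC | intermediate
4 | lithium 1-(1-ethoxyvinyl)-2,3-dimethoxy-4-oxocyclobut-2-en-1-olate (racemic) | C=C(OCC)C1(O[Li])C(OC)=C(OC)C1=O | intermediate
5 | 1-(1-ethoxyvinyl)-2,3-dimethoxy-4-oxocyclobut-2-en-1-yl trifluoroacetate (racemic) | C=C(OCC)C1(OC(=O)C(F)(F)F)C(OC)=C(OC)C1=O | intermediate
6 | 3-(1-ethoxyvinyl)-4-methoxycyclobut-3-ene-1,2-dione | C=C(OCC)C1=C(OC)C(=O)C1=O | intermediate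
7 | vinylmagnesium bromide | C=C[Mg]Br | starting material
8 | 2-(1-ethoxyvinyl)-4-hydroxy-3-methoxy-4-vinylcyclobut-2-en-1-one (racemic) | C=CC1(O)C(OC)=C(C(=C)OCC)C1=O | intermediate
9 | 2-(1-ethoxyvinyl)-3,4-dimethoxy-4-vinylcyclobut-2-en-1-one (racemic) | C=CC1(OC)C(OC)=C(C(=C)OCC)C1=O | intermediate
10 | (3Z)-2-(1-ethoxyvinyl)-3,4-dimethoxyhexa-1,3,5-trien-1-one (dienylketene) | O=C=C(C(=C)OCC)/C(OC)=C(/OC)C=C | intermediate
11 | 2-(1-ethoxyvinyl)-3,4-dimethoxycyclohexa-2,4-dien-1-one | C=C(OCC)C1=C(OC)C(OC)=CCC1=O | intermediate
12 | 2-(1-ethoxyvinyl)-3,4-dimethoxyphenol | C=C(OCC)c1c(O)ccc(OC)c1OC | intermediate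
13 | 1-(6-hydroxy-2,3-dimethoxyphenyl)ethan-1-one | CC(=O)c1c(O)ccc(OC)c1OC | intermediate
14 | 1,2,4,5-tetramethoxybenzene | COc1cc(OC)c(OC)cc1OC | starting material
15 | 2,3,5,6-tetramethoxyphenyllithium | [Li]c1c(OC)c(OC)cc(OC)c1OC | intermediate
16 | 2,3,5,6-tetramethoxybenzoic acid | COc1cc(OC)c(OC)c(C(=O)O)c1OC | intermediate
17 | 2,3,5,6-tetramethoxybenzoyl chloride | COc1cc(OC)c(OC)c(C(=O)Cl)c1OC | intermediate
18 | dilithium enolate–phenoxide of 13 (lithium 2-(1-lithiooxyvinyl)-3,4-dimethoxyphenoxide) | C=C(O[Li])c1c(O[Li])ccc(OC)c1OC | intermediate
19 | 1-(6-hydroxy-2,3-dimethoxyphenyl)-3-(2,3,5,6-tetramethoxyphenyl)propane-1,3-dione | COc1cc(OC)c(OC)c(C(=O)CC(=O)c2c(O)ccc(OC)c2OC)c1OC | intermediate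
20 | 5,6,2',3',5',6'-hexamethoxyflavone (5,6-dimethoxy-2-(2,3,5,6-tetramethoxyphenyl)-4H-chromen-4-one) | COc1cc(OC)c(OC)c(-c2cc(=O)c3c(OC)c(OC)ccc3o2)c1OC | target

Total step count: 9. Longest linear sequence: 7 steps (steps 1, 2, 3, 4, 5, 8, 9); steps 6 and 7 are the two-step ring B branch that joins at step 8.

Steps most likely to fail

Step 1. The electron-rich enol ether may not survive the acylative ionisation: it can be hydrolysed to the ketone, trifluoroacetylated at its CH2 terminus, or drawn into a ring-enlarging acyl shift of the carbinol, and the 2-alkoxydiene in 6 may dimerise on standing. The fallback replaces the masked acetyl group by an acid-stable silylalkyne; it sets out from 2 and comes back to the route at 13. Lithium (trimethylsilyl)acetylide (ethynyltrimethylsilane, n-BuLi, THF, −78 °C) is added to 2 to give 4-hydroxy-2,3-dimethoxy-4-[(trimethylsilyl)ethynyl]cyclobut-2-en-1-one F1. Catalytic conc. HCl in CH2Cl2 rearranges it to 3-methoxy-4-[(trimethylsilyl)ethynyl]cyclobut-3-ene-1,2-dione F2. Addition of 7 as in step 2 should give 4-hydroxy-3-methoxy-2-[(trimethylsilyl)ethynyl]-4-vinylcyclobut-2-en-1-one F3, and methylation as in step 3 should give 3,4-dimethoxy-2-[(trimethylsilyl)ethynyl]-4-vinylcyclobut-2-en-1-one F4. The same thermal ring expansion in toluene should give 3,4-dimethoxy-2-[(trimethylsilyl)ethynyl]phenol F5. Acid-catalysed Markovnikov hydration with protodesilylation (TsOH·H2O, aqueous MeCN, reflux) should then deliver 13.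

Step 4. The transient ketene may be intercepted intermolecularly by the nucleophilic enol ether or by phenol already formed, and the o-hydroxyaryl enol ether may oligomerise at 110 °C, eroding the mass balance. The fallback inverts the order of unmasking and ring expansion, so that no enol ether is present during the thermolysis; it sets out from 9 and comes back at 13. Mild hydrolysis of 9 (oxalic acid on wet silica gel, CH2Cl2, rt) should give 2-acetyl-3,4-dimethoxy-4-vinylcyclobut-2-en-1-one F6. The same conrotatory opening and 6π closure in dilute toluene at 110 °C should then give 13 directly, its phenol being tied up at once in a hydrogen bond to the acetyl group.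

Step 3. The tertiary, doubly allylic alcohol may resist alkylation, a transient alkoxide may open the four-membered ring, and 8 may begin to ring-expand while the methylation is still incomplete. The fallback omits the methylation at this stage and differentiates the two phenols afterwards; it sets out from 8 and comes back at 13. Heating 8 in degassed toluene should give the hydroquinone 2-(1-ethoxyvinyl)-3-methoxybenzene-1,4-diol F7 by the hydroxy variant of the same rearrangement. Dilute HCl in THF then gives 1-(3,6-dihydroxy-2-methoxyphenyl)ethan-1-one F8. Mono-methylation (MeI, 1.05 equiv, K2CO3, acetone) should take place at the 3-hydroxyl, which is not hydrogen-bonded to the ketone, to give 13.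

Further compounds
F1 | step 1 | 4-hydroxy-2,3-dimethoxy-4-[(trimethylsilyl)ethynyl]cyclobut-2-en-1-one (racemic) | C[Si](C)(C)C#CC1(O)C(OC)=C(OC)C1=O
F2 | step 1 | 3-methoxy-4-[(trimethylsilyl)ethynyl]cyclobut-3-ene-1,2-dione | COC1=C(C#C[Si](C)(C)C)C(=O)C1=O
F3 | step 1 | 4-hydroxy-3-methoxy-2-[(trimethylsilyl)ethynyl]-4-vinylcyclobut-2-en-1-one (racemic) | C=CC1(O)C(OC)=C(C#C[Si](C)(C)C)C1=O
F4 | step 1 | 3,4-dimethoxy-2-[(trimethylsilyl)ethynyl]-4-vinylcyclobut-2-en-1-one (racemic) | C=CC1(OC)C(OC)=C(C#C[Si](C)(C)C)C1=O
F5 | step 1 | 3,4-dimethoxy-2-[(trimethylsilyl)ethynyl]phenol | COc1ccc(O)c(C#C[Si](C)(C)C)c1OC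
F6 | step 4 | 2-acetyl-3,4-dimethoxy-4-vinylcyclobut-2-en-1-one (racemic) | C=CC1(OC)C(OC)=C(C(C)=O)C1=O
F7 | step 3 | 2-(1-ethoxyvinyl)-3-methoxybenzene-1,4-diol | C=C(OCC)c1c(O)ccc(O)c1OC
F8 | step 3 | 1-(3,6-dihydroxy-2-methoxyphenyl)ethan-1-one | CC(=O)c1c(O)ccc(O)c1OC
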